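At 6.0 min, the end of the feed, the flask is read for substrate and solvolysis product. The maple and elm runs had the same doses of both nucleophiles but less substrate than the flask.

| setting | maple | elm | flask |
|---|---|---|---|
| substrate | 0.0050 M | 0.0075 M | 0.010 M |
| first nucleophile | 5 mM (fed, over 6.0 min) | 5 mM (fed, over 6.0 min) | 5.00 mM (fed, over 6.0 min) |
| second nucleophile | 0.020 M | 0.020 M | 0.0200 M |
| remark | run made earlier; the fed solution adds 0.10 times the starting volume | run made earlier; the fed solution adds 0.10 times the starting volume | the fed solution adds 0.10 times the starting volume |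
| time |  |  | 6.0 min |

1. amount of solvolysis product in the flask at 6.0 min, in percent of the substrate charged
2. amount of substrate in the flask at 6.0 min, in percent of the substrate charged

| run | time / min | solvolysis product / % | substrate / % |
|---|---|---|---|
| maple | 0.250 | 0.9 | 98.8 |
| maple | 0.417 | 1.6 | 98.4 |
| maple | 0.667 | 2.4 | 97.2 |
| maple | 1.00 | 3.4 | 96.3 |
| maple | 1.50 | 5.6 | 94.6 |
| maple | 2.50 | 8.9 | 90.9 |
| maple | 4.00 | 13.8 | 85.6 |
| elm | 0.250 | 0.9 | 99.0 |
| elm | 0.417 | 1.6 | 98.8 |
| elm | 0.667 | 2.6 | 97.3 |
| elm | 1.00 | 3.7 | 96.1 |
| elm | 1.50 | 5.8 | 94.3 |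
| elm | 2.50 | 9.6 | 90.8 |
| elm | 4.00 | 14.6 | 85.8 |

(scatter of a reading: 0.3 percentage points)

The quantity to follow is the fraction of substrate left. In a first-order loss it falls as exp(−kt), whatever the charge or the dilution by the feed. At 4.00 min the substrate readings of maple and elm differ by 0.2 percentage points, within the scatter of 0.3 points, although elm held more substrate. The two runs together give 0.0386 min⁻¹ as the decay constant, the logarithm of one over the fraction of substrate left, divided by the time.

Carried to the flask at 6.0 min, this constant leaves 79.3 % substrate. At 4.00 min in the two runs, nearly all of the lost substrate read as solvolysis product, so this reckoning puts solvolysis product in the flask at 20.7 %.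

The forecast gives 20.1 % solvolysis product and 79.5 % substrate, its solvolysis product lying below this reckoning, “allowing slightly for possible capture”.

The flask gives 20.2 % solvolysis product and 79.2 % substrate.

    substrate + intermediate → side product (k = 0.0545 L mol⁻¹ s⁻¹)
    substrate → intermediate (k = 6.47 × 10⁻⁴ s⁻¹)
    first nucleophile + intermediate → target (k = 84.6 L mol⁻¹ s⁻¹)
    first nucleophile ⇌ dormant form (K = 3.53, k = 2.32 × 10⁻⁴ s⁻¹)
    second nucleophile + intermediate → other capture product (k = 8.21 L mol⁻¹ s⁻¹)
    intermediate → solvolysis product (k = 13.1 s⁻¹)

During the feed, substrate in the flask went to intermediate, the rate-limiting step, with a decay constant of 0.0389 min⁻¹ beside the carried 0.0386 min⁻¹, while the intermediate stood at 0 % and first nucleophile climbed to 95.4 % of its charge. At 6.00 min the flask also held target at 0.285 % and other capture product at 0.242 %. Carried to 15 min, the decay constant leaves 56.0 %, and the same flask read then holds 55.9 % substrate.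

The readings are simulated for substances that don't exist.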